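Count the turnovers. In every flask below, a free catalyst turns starting material into product while a protic impurity sits beside them, and you have to rank the recipes.

| setting | oak | birch | maple | north-west | north-east | south | south-west | south-east | west |
|---|---|---|---|---|---|---|---|---|---|
| starting material | 0.050 M | 0.050 M | 0.089 M | 0.050 M | 0.15 M | 0.15 M | 0.050 M | 0.080 M | 0.050 M |
| protic impurity | 0.017 M | 0.10 M | 0.050 M | 0.0500 M | 0.0500 M | 0.0500 M | 0.0120 M | 0.0800 M | 0.0120 M |
| free catalyst | 15 mol% | 15 mol% | 15 mol% | 15 mol% | 25 mol% | 15 mol% | 10 mol% | 5 mol% | 8 mol% |
| remark | run made earlier | run made earlier | run made earlier |  |  |  |  |  |  |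
| time |  |  |  | 80 min | 80 min | 80 min | 80 min | 80 min | 80 min |

- all flasks from highest to lowest amount of product, in percent of the starting material charged, at 80 min (north-west / north-east / south / south-west / south-east / west)
- the same order at 8.0 min (north-west / north-east / south / south-west / south-east / west)
- the amount of product, in percent of the starting material charged of the flask you put first, at 80 min
- the amount of product, in percent of the starting material charged of the flask you put last, at 80 min

- the analysis behind the earlier runs scatters by 1 percentage point, standard deviation

| run | time / min | product / % |
|---|---|---|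
| oak | 5.00 | 31.1 |
| oak | 6.00 | 35.7 |
| oak | 10.0 | 48.6 |
| oak | 15.0 | 55.4 |
| oak | 25.0 | 63.7 |
| oak | 40.0 | 69.9 |
| oak | 60.0 | 73.1 |
| birch | 5.00 | 30.4 |
| birch | 6.00 | 35.9 |
| birch | 10.0 | 43.2 |
| birch | 15.0 | 50.7 |
| birch | 25.0 | 56.6 |
| birch | 40.0 | 60.6 |
| birch | 60.0 | 59.7 |
| maple | 5.00 | 39.6 |
| maple | 15.0 | 65.1 |
| maple | 25.0 | 67.4 |
| maple | 40.0 | 72.4 |
| maple | 60.0 | 73.2 |

(standard deviation of a reading: 1 percentage point)

Read the last rows of these runs. The turnover count (the turnover number) is the product made divided by the catalyst charged, both in percent of the starting material.

Oak ends at 73.1 % from 15 mol%, a count of 4.87, with 3.2 percentage points gained over its last interval. Maple has 1.78 times oak's starting material and 0.562 equivalents of impurity against oak's 0.340, yet it reads 4.88, the same count within the scatter. Birch, with 2.00 equivalents of impurity, reads 4.04 at 40.0 min, lower than maple. So I carry 4.88 as my estimate of the count for flasks with fewer equivalents of impurity than birch.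

Now multiply by the loading. South-east, at 5 mol%, comes to about 24.4 %, west at 8 mol% to 39.0 %, and south-west at 10 mol% to 48.8 %. North-west has birch's loading and half its impurity, so I expect it no lower than birch's 60.6 %, which is more than my south-west figure. South has 0.333 equivalents of impurity, close to oak, so I put it near 73.2 %. For north-east the count gives 122 %, more than the whole charge, so it sets no ceiling there, and I simply place that flask first. My order is north-east, south, north-west, south-west, west, south-east.

The forecast gives north-east > south > south-west > north-west > west > south-east at 80 min and north-east > south > north-west > south-west > west > south-east at 8.0 min, with 87 % (80 % to 93 %) on top and 51 % (42 % to 58 %) at the bottom. Its ground is that “the catalyst is dying rather than the reaction reaching a limit”. We part on the places of north-west and south-west, and on south-east: its 51 % from 5 mol% means 10.2 turnovers, twice my count.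

South-east gives 27.9 %, which is 23 points under the forecast, and north-east gives 81.6 %. The full order is north-east > south > north-west > south-west > west > south-east at 80 min and north-east > south > north-west > south-west > west > south-east at 8.0 min.

    starting material + free catalyst → catalyst intermediate (k = 0.358 L mol⁻¹ s⁻¹)
    catalyst intermediate → free catalyst + product (k = 0.0442 s⁻¹)
    starting material + protic impurity → quenched substrate (k = 0.00571 L mol⁻¹ s⁻¹)
    catalyst intermediate → spent catalyst (k = 0.00789 s⁻¹)

At 80.0 min south-east holds 99.7 % of its catalyst as spent catalyst and 0.272 % as free catalyst, with 14.9 % of the starting material still there. Its count is 5.58 turnovers, above my estimate of 4.88. The neighbour of south-east with 0.020 M of protic impurity ends with 49.0 % of its starting material still there and 28.0 % of product, again 5.60 turnovers.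

The readings were computed for substances that don't exist, and the scatter is random.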